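**Retrosynthetic overview**
1. Target ⇐ desilylation ⇐ transannular C–O bond formation (C10–O onto C3, with hydration/cyclodehydration) in a ten-membered γ-hydroxy ynone; this closes the 3(2H)-furanone and is the key step.
2. Ten-membered ynone ⇐ carbonylative macrocyclisation of a seco Z-alkenyl iodide / terminal propargylic alcohol; CO becomes C3 (new method).
3. Seco cis-lactone ⇐ indium Barbier allylation/lactonisation of a Z-β-iodoenal (C4–C6, C15) with a 2-(bromomethyl)enoate (C1, C2, C7–C14); sets C6 and C7.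
4. Bromide ⇐ proline aldol of acetone with 2,2-dimethoxyacetaldehyde (C8), chelation-controlled ethynylation (C10), vinylalumination, SN2′ bromination; iodoenal ⇐ but-2-yne-1,4-diol.
5. Ring order: γ-lactone, then ten-membered carbocycle, then furanone (oxygen bridge).

Assumption: germacrane numbering is used (C1 ketone, C2=C3, C4=C5, C6 lactone carbinol, C7, C8 ester carbinol, C9, C10 quaternary, C11–C13 methylene lactone, C14 methyl, C15 CH2O). The SMILES is read as 4Z,6S,7R,8R,10R, i.e. a cis-fused lactone with 1,3-anti oxygens at C8/C10.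

**Fragment B (iodoenal)**

Step 1
Reactants: 1 but-2-yne-1,4-diol
Product: 2 4-{[tert-butyl(diphenyl)silyl]oxy}but-2-yn-1-ol
Conditions: TBDPSCl (1 equiv; 1 in 3-fold excess), imidazole, DMF, 0 → 23 °C
Reagents that add atoms: tert-butyl(chloro)diphenylsilane, CC(C)(C)[Si](Cl)(c1ccccc1)c1ccccc1
Why: Imidazole-promoted O-silylation of a symmetrical diol used in excess gives the mono-ether; no stereocentre.

Step 2
Reactants: 2 4-{[tert-butyl(diphenyl)silyl]oxy}but-2-yn-1-ol
Product: 3 (2Z)-4-{[tert-butyl(diphenyl)silyl]oxy}-3-iodobut-2-en-1-ol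
Conditions: NaAlH2(OCH2CH2OMe)2, THF, 0 °C; then I2, −78 → 0 °C
Reagents that add atoms: iodine, II
Why: Hydroxyl-directed trans-hydroalumination puts Al on the distal alkyne carbon and iodinolysis proceeds with retention, so I is cis to CH2OH (Z); this fixes the later 4Z olefin.

Step 3
Reactants: 3 (2Z)-4-{[tert-butyl(diphenyl)silyl]oxy}-3-iodobut-2-en-1-ol
Product: 4 (2Z)-4-{[tert-butyl(diphenyl)silyl]oxy}-3-iodobut-2-enal
Conditions: MnO2, CH2Cl2, 23 °C
Reagents that add atoms: none
Why: Neutral allylic alcohol oxidation with MnO2 leaves the Z-iodoalkene and the silyl ether untouched.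

**Fragment A (allyl bromide)**

Step 4
Reactants: 5 acetone; 6 2,2-dimethoxyacetaldehyde
Product: 7 (4R)-4-hydroxy-5,5-dimethoxypentan-2-one
Conditions: L-proline (30 mol %), acetone/DMSO, 23 °C
Reagents that add atoms: none
Why: Proline-catalysed direct asymmetric aldol (enamine, Houk–List transition state): re-face attack on the aldehyde gives the 4R carbinol, the future C8.

Step 5
Reactants: 7 (4R)-4-hydroxy-5,5-dimethoxypentan-2-one
Product: 8 (3R,5R)-6,6-dimethoxy-3-methylhex-1-yne-3,5-diol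
Conditions: HC≡CMgBr (3.2 equiv), THF/CH2Cl2, −78 → −20 °C
Reagents that add atoms: ethynylmagnesium bromide, C#C[Mg]Br
Why: Chelation-controlled Grignard addition (six-membered Mg chelate of the β-alkoxide and ketone, axial attack) gives the 1,3-anti diol, so 3R = C10 R; the minor epimer is removed by chromatography.

Step 6
Reactants: 8 (3R,5R)-6,6-dimethoxy-3-methylhex-1-yne-3,5-diol
Product: 10 (2R,4R)-1,1-dimethoxy-4-methyl-4-[(triethylsilyl)oxy]hex-5-yn-2-yl 2-methylpropanoate, via mono-isobutyrate 9 (not isolated)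
Conditions: iPrCOCl, pyridine, DMAP (cat.), CH2Cl2, 0 °C; then TESOTf, 2,6-lutidine, −78 → 0 °C
Reagents that add atoms: 2-methylpropanoyl chloride, CC(C)C(=O)Cl; triethylsilyl trifluoromethanesulfonate, CC[Si](CC)(CC)OS(=O)(=O)C(F)(F)F
Why: Acyl chloride/pyridine acylation is selective for the secondary alcohol and the hindered tertiary propargylic alcohol is then silylated by the silyl triflate; no stereocentre is touched.

Step 7
Reactants: 10 (2R,4R)-1,1-dimethoxy-4-methyl-4-[(triethylsilyl)oxy]hex-5-yn-2-yl 2-methylpropanoate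
Product: 11 (2R,4R)-4-methyl-1-oxo-4-[(triethylsilyl)oxy]hex-5-yn-2-yl 2-methylpropanoate
Conditions: TESOTf, 2,4,6-collidine, CH2Cl2, 0 °C; then H2O
Reagents that add atoms: water, O
Why: Chemoselective dimethyl acetal cleavage via the collidinium salt and hydrolysis (silyl triflate/collidine method); non-basic, so ester, silyl ether and the α-acyloxy stereocentre survive (aldehyde used crude).

Step 8
Reactants: 11 (2R,4R)-4-methyl-1-oxo-4-[(triethylsilyl)oxy]hex-5-yn-2-yl 2-methylpropanoate; 12 methyl propiolate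
Product: 14 methyl (4R,6R)-3-hydroxy-6-methyl-2-methylidene-4-[(2-methylpropanoyl)oxy]-6-[(triethylsilyl)oxy]oct-7-ynoate (C3 epimers), via vinylalane 13 (not isolated)
Conditions: iBu2AlH, NMO, THF, 0 °C, then 12; then 11, −20 → 0 °C, cold quench
Reagents that add atoms: none
Why: Vinylalumination (aluminium Morita–Baylis–Hillman equivalent): hydroalumination of 12 gives the α-aluminoacrylate, which adds 1,2 to the aldehyde without amine base, so C8 is not epimerised; the new carbinol centre is erased in step 9.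

Step 9
Reactants: 14 methyl (4R,6R)-3-hydroxy-6-methyl-2-methylidene-4-[(2-methylpropanoyl)oxy]-6-[(triethylsilyl)oxy]oct-7-ynoate
Product: 15 methyl (2Z,4R,6R)-2-(bromomethyl)-6-methyl-4-[(2-methylpropanoyl)oxy]-6-[(triethylsilyl)oxy]oct-2-en-7-ynoate
Conditions: NBS, Me2S, CH2Cl2, 0 → 23 °C
Reagents that add atoms: N-bromosuccinimide, O=C1CCC(=O)N1Br
Why: Corey–Kim-type activation with SN2′ bromide delivery (allylic transposition) gives the thermodynamically preferred Z-2-(bromomethyl)enoate.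

**Union and end game**

Step 10
Reactants: 15 methyl (2Z,4R,6R)-2-(bromomethyl)-6-methyl-4-[(2-methylpropanoyl)oxy]-6-[(triethylsilyl)oxy]oct-2-en-7-ynoate; 4 (2Z)-4-{[tert-butyl(diphenyl)silyl]oxy}-3-iodobut-2-enal
Product: 18 (1R,3R)-1-[(2R,3R)-2-[(1Z)-3-{[tert-butyl(diphenyl)silyl]oxy}-2-iodoprop-1-en-1-yl]-4-methylidene-5-oxooxolan-3-yl]-3-hydroxy-3-methylpent-4-yn-1-yl 2-methylpropanoate, via allylindium 16 (not isolated), via hydroxy ester 17 (not isolated)
Conditions: In powder, THF/H2O (1:1), 23 °C; then 1 M HCl, THF, 23 °C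
Reagents that add atoms: none
Why: Indium Barbier allylation through a chair transition state, then acid lactonisation: the Z-allylindium carries C8 axial and gives the syn adduct, hence the cis-lactone (C6/C7); A(1,3) strain holds H8 in the olefin plane and the aldehyde adds anti to the C9 methylene with the small acyloxy group on the attacked side (Felkin–Anh-type), setting C7 relative to C8; HCl also removes the TES ether.

Step 11
Reactants: 18 (1R,3R)-1-[(2R,3R)-2-[(1Z)-3-{[tert-butyl(diphenyl)silyl]oxy}-2-iodoprop-1-en-1-yl]-4-methylidene-5-oxooxolan-3-yl]-3-hydroxy-3-methylpent-4-yn-1-yl 2-methylpropanoate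
Product: 19 (4Z,6S,7R,8R,10R)-15-{[tert-butyl(diphenyl)silyl]oxy}-10-hydroxy-8-[(2-methylpropanoyl)oxy]-3-oxogermacra-4,11(13)-dien-1-yn-12,6-olide
Conditions: PdCl2(PPh3)2 (10 mol %), CuI (5 mol %), iPr2NEt, CO (1 atm), THF (0.001 M, slow addition), 35 °C
Reagents that add atoms: carbon monoxide, [C-]#[O+]
Why: Proposed new method: a carbonylative Sonogashira coupling used as a macrocyclisation to a ten-membered cyclic ynone. Zerovalent palladium inserts into the Z-alkenyl C–I bond with retention, CO insertion gives the acyl-palladium, the copper acetylide of the tertiary propargylic alcohol transmetalates and reductive elimination closes the ring. CO-free coupling would need a more strained nine-membered enyne, so insertion precedes ring closure. The two chains are cis on the lactone and, with the Z-olefin and the gem-disubstituted carbinol, hold the termini close; the planar Z-enynone fits the ring without strongly bending the alkyne. The closest known reactions are the intermolecular carbonylative Sonogashira coupling of alkenyl iodides with propargylic alcohols and carbonylative Stille macrocyclisation. No stereocentre is formed and the hindered amine spares the methylene lactone.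

Step 12
Reactants: 19 (4Z,6S,7R,8R,10R)-15-{[tert-butyl(diphenyl)silyl]oxy}-10-hydroxy-8-[(2-methylpropanoyl)oxy]-3-oxogermacra-4,11(13)-dien-1-yn-12,6-olide
Product: 22 (4Z,6S,7R,8R,10R)-15-hydroxy-8-[(2-methylpropanoyl)oxy]-1-oxo-3,10-epoxygermacra-2,4,11(13)-trien-12,6-olide (CNP0176924.5), via hydrated diketone 20 (not isolated), via silyl furanone 21 (not isolated)
Conditions: (4-CF3C6H4)3PAuCl (5 mol %), AgOTf (5 mol %), toluene/H2O (2 equiv), 23 °C; then HF·pyridine, THF, 0 → 23 °C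
Reagents that add atoms: water, O
Why: Gold-catalysed hydration–cyclodehydration of a γ-hydroxy ynone (known for open-chain substrates) run transannularly: water adds at C1, the C10 hydroxyl closes 5-exo onto C3 and water is lost, forming the O–C3 bond and the furanone while the C10–O bond is never broken (10R retained); the protected C15 oxygen cannot compete, and HF·pyridine then removes the silyl ether.

**Compound list**
1 | but-2-yne-1,4-diol | OCC#CCO | starting material
2 | 4-{[tert-butyl(diphenyl)silyl]oxy}but-2-yn-1-ol | OCC#CCO[Si](c1ccccc1)(c1ccccc1)C(C)(C)C | intermediate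
3 | (2Z)-4-{[tert-butyl(diphenyl)silyl]oxy}-3-iodobut-2-en-1-ol | OC/C=C(/CO[Si](c1ccccc1)(c1ccccc1)C(C)(C)C)I | intermediate
4 | (2Z)-4-{[tert-butyl(diphenyl)silyl]oxy}-3-iodobut-2-enal | O=C/C=C(/CO[Si](c1ccccc1)(c1ccccc1)C(C)(C)C)I | intermediate
5 | acetone | CC(C)=O | starting material
6 | 2,2-dimethoxyacetaldehyde | COC(OC)C=O | starting material
7 | (4R)-4-hydroxy-5,5-dimethoxypentan-2-one | CC(=O)C[C@@H](O)C(OC)OC | intermediate
8 | (3R,5R)-6,6-dimethoxy-3-methylhex-1-yne-3,5-diol | C#C[C@@](C)(C[C@@H](O)C(OC)OC)O | intermediate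
9 | (2R,4R)-4-hydroxy-1,1-dimethoxy-4-methylhex-5-yn-2-yl 2-methylpropanoate (formed and used in the flask) | C#C[C@@](C)(C[C@@H](OC(=O)C(C)C)C(OC)OC)O | intermediate
10 | (2R,4R)-1,1-dimethoxy-4-methyl-4-[(triethylsilyl)oxy]hex-5-yn-2-yl 2-methylpropanoate | C#C[C@@](C)(C[C@@H](OC(=O)C(C)C)C(OC)OC)O[Si](CC)(CC)CC | intermediate
11 | (2R,4R)-4-methyl-1-oxo-4-[(triethylsilyl)oxy]hex-5-yn-2-yl 2-methylpropanoate | C#C[C@@](C)(C[C@@H](OC(=O)C(C)C)C=O)O[Si](CC)(CC)CC | intermediate
12 | methyl propiolate | C#CC(=O)OC | starting material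
13 | methyl 2-(diisobutylalumanyl)prop-2-enoate (formed and used in the flask) | C=C(C(=O)OC)[Al](CC(C)C)CC(C)C | intermediate
14 | methyl (4R,6R)-3-hydroxy-6-methyl-2-methylidene-4-[(2-methylpropanoyl)oxy]-6-[(triethylsilyl)oxy]oct-7-ynoate (C3 epimers) | C#C[C@@](C)(C[C@@H](OC(=O)C(C)C)C(O)C(=C)C(=O)OC)O[Si](CC)(CC)CC | intermediate
15 | methyl (2Z,4R,6R)-2-(bromomethyl)-6-methyl-4-[(2-methylpropanoyl)oxy]-6-[(triethylsilyl)oxy]oct-2-en-7-ynoate | C#C[C@@](C)(C[C@@H](OC(=O)C(C)C)/C=C(\CBr)C(=O)OC)O[Si](CC)(CC)CC | intermediate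
16 | monovalent allylindium from 15 (In in place of Br; formed and used in the flask) | C#C[C@@](C)(C[C@@H](OC(=O)C(C)C)/C=C(\C[In])C(=O)OC)O[Si](CC)(CC)CC | intermediate
17 | methyl (3S,4R,6R)-3-[(1R,2Z)-4-{[tert-butyl(diphenyl)silyl]oxy}-1-hydroxy-3-iodobut-2-en-1-yl]-6-methyl-2-methylidene-4-[(2-methylpropanoyl)oxy]-6-[(triethylsilyl)oxy]oct-7-ynoate (formed and used in the flask) | COC(=O)C(=C)[C@@H]([C@@H](O)/C=C(/CO[Si](c1ccccc1)(c1ccccc1)C(C)(C)C)I)[C@H](OC(=O)C(C)C)C[C@](C)(C#C)O[Si](CC)(CC)CC | intermediate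
18 | (1R,3R)-1-[(2R,3R)-2-[(1Z)-3-{[tert-butyl(diphenyl)silyl]oxy}-2-iodoprop-1-en-1-yl]-4-methylidene-5-oxooxolan-3-yl]-3-hydroxy-3-methylpent-4-yn-1-yl 2-methylpropanoate | C=C1C(=O)O[C@@H](/C=C(/CO[Si](c2ccccc2)(c2ccccc2)C(C)(C)C)I)[C@H]1[C@H](OC(=O)C(C)C)C[C@@](C)(O)C#C | intermediate
19 | (4Z,6S,7R,8R,10R)-15-{[tert-butyl(diphenyl)silyl]oxy}-10-hydroxy-8-[(2-methylpropanoyl)oxy]-3-oxogermacra-4,11(13)-dien-1-yn-12,6-olide | C=C1C(=O)O[C@H]2/C=C(/CO[Si](c3ccccc3)(c3ccccc3)C(C)(C)C)C(=O)C#C[C@](C)(O)C[C@@H](OC(=O)C(C)C)[C@@H]12 | intermediate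
20 | (4Z,6S,7R,8R,10R)-15-{[tert-butyl(diphenyl)silyl]oxy}-10-hydroxy-8-[(2-methylpropanoyl)oxy]-1,3-dioxogermacra-4,11(13)-dien-12,6-olide (formed and used in the flask) | C=C1C(=O)O[C@H]2/C=C(/CO[Si](c3ccccc3)(c3ccccc3)C(C)(C)C)C(=O)CC(=O)[C@](C)(O)C[C@@H](OC(=O)C(C)C)[C@@H]12 | intermediate
21 | (4Z,6S,7R,8R,10R)-15-{[tert-butyl(diphenyl)silyl]oxy}-8-[(2-methylpropanoyl)oxy]-1-oxo-3,10-epoxygermacra-2,4,11(13)-trien-12,6-olide (formed and used in the flask) | C=C1C(=O)O[C@H]2/C=C(/CO[Si](c4ccccc4)(c4ccccc4)C(C)(C)C)C3=CC(=O)[C@@](C)(C[C@@H](OC(=O)C(C)C)[C@@H]12)O3 | intermediate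
22 | (4Z,6S,7R,8R,10R)-15-hydroxy-8-[(2-methylpropanoyl)oxy]-1-oxo-3,10-epoxygermacra-2,4,11(13)-trien-12,6-olide | C=C1C(=O)O[C@H]2/C=C(/CO)C3=CC(=O)[C@@](C)(C[C@@H](OC(=O)C(C)C)[C@@H]12)O3 | target

**Step count**
Total: 12 steps. Longest linear sequence: 9 steps (steps 4–12, from acetone and 2,2-dimethoxyacetaldehyde); the iodoenal branch is 3 steps (steps 1–3).

**Three steps most likely to fail**

Step 11 (new carbonylative macrocyclisation). Risks are oligomerisation, alkyne homocoupling and trapping of the acyl-palladium before ring closure. The fallback uses known reactions only; it sets out from 18 and comes back at 19. Stille coupling of 18 with Bu3SnCH2OH (Pd(PPh3)4, dioxane, 80 °C) replaces iodine by CH2OH and gives the seco allylic alcohol F1. MnO2 oxidation gives the seco enal F2. NIS with AgNO3 (cat.) in acetone converts the terminal alkyne into the iodoalkyne enal F3. Intramolecular Nozaki–Hiyama–Kishi coupling (CrCl2, NiCl2 cat., THF, high dilution) forms the C2–C3 bond and gives the ten-membered propargylic alcohol F4 as C3 epimers. Dess–Martin oxidation then gives 19.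

Step 10 (Barbier allylation). The syn selectivity is reliable, but the facial selectivity at C7 relative to the C8 acyloxy centre rests on an acyclic model and could be low or reversed. The fallback replaces substrate control by catalyst control; it sets out from 14 and comes back at 17. Acetylation (Ac2O, DMAP) gives the allylic acetate F5. Copper-catalysed SN2′ borylation (B2pin2, CuCl, Xantphos, KOtBu cat., THF) gives the configurationally fixed allylboronate F6 (CH2B cis to C8). Allylboration of 4 catalysed by the chiral phosphoric acid (R)-TRIP proceeds through a closed chair, so the fixed olefin geometry gives the syn relationship and the catalyst chooses the aldehyde face (6R carbinol of 17). The borate is hydrolysed to 17, which is lactonised and desilylated with HCl as in step 10.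

Step 12 (transannular C–O closure). On the strained ynone, gold could trigger other alkyne pathways or incomplete cyclodehydration. The fallback is the classical amine route; it sets out from 19 and comes back at 21. Excess Et2NH adds to the ynone at C1 and, reversibly, to the methylene lactone, giving the bis-amine adduct F7. Aqueous AcOH hydrolyses the enaminone with ring closure of the C10 hydroxyl onto C3 and gives the amine-masked furanone F8. MeI followed by NaHCO3 eliminates the amine and restores the methylene lactone, giving 21, which is desilylated with HF·pyridine as in step 12.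

**Further compounds**
F1 | step 11 | (1R,3R)-1-[(2S,3R)-2-[(1E)-3-{[tert-butyl(diphenyl)silyl]oxy}-2-(hydroxymethyl)prop-1-en-1-yl]-4-methylidene-5-oxooxolan-3-yl]-3-hydroxy-3-methylpent-4-yn-1-yl 2-methylpropanoate | C=C1C(=O)O[C@@H](/C=C(/CO[Si](c2ccccc2)(c2ccccc2)C(C)(C)C)CO)[C@H]1[C@H](OC(=O)C(C)C)C[C@@](C)(O)C#C
F2 | step 11 | (1R,3R)-1-[(2S,3R)-2-[(1Z)-3-{[tert-butyl(diphenyl)silyl]oxy}-2-formylprop-1-en-1-yl]-4-methylidene-5-oxooxolan-3-yl]-3-hydroxy-3-methylpent-4-yn-1-yl 2-methylpropanoate | C=C1C(=O)O[C@@H](/C=C(/CO[Si](c2ccccc2)(c2ccccc2)C(C)(C)C)C=O)[C@H]1[C@H](OC(=O)C(C)C)C[C@@](C)(O)C#C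
F3 | step 11 | (1R,3R)-1-[(2S,3R)-2-[(1Z)-3-{[tert-butyl(diphenyl)silyl]oxy}-2-formylprop-1-en-1-yl]-4-methylidene-5-oxooxolan-3-yl]-3-hydroxy-5-iodo-3-methylpent-4-yn-1-yl 2-methylpropanoate | C=C1C(=O)O[C@@H](/C=C(/CO[Si](c2ccccc2)(c2ccccc2)C(C)(C)C)C=O)[C@H]1[C@H](OC(=O)C(C)C)C[C@@](C)(O)C#CI
F4 | step 11 | (4Z,6S,7R,8R,10R)-15-{[tert-butyl(diphenyl)silyl]oxy}-3,10-dihydroxy-8-[(2-methylpropanoyl)oxy]germacra-4,11(13)-dien-1-yn-12,6-olide (C3 epimers) | C=C1C(=O)O[C@H]2/C=C(/CO[Si](c3ccccc3)(c3ccccc3)C(C)(C)C)C(O)C#C[C@](C)(O)C[C@@H](OC(=O)C(C)C)[C@@H]12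
F5 | step 10 | methyl (4R,6R)-3-acetoxy-6-methyl-2-methylidene-4-[(2-methylpropanoyl)oxy]-6-[(triethylsilyl)oxy]oct-7-ynoate (C3 epimers) | C#C[C@@](C)(C[C@@H](OC(=O)C(C)C)C(OC(C)=O)C(=C)C(=O)OC)O[Si](CC)(CC)CC
F6 | step 10 | methyl (2E,4R,6R)-6-methyl-4-[(2-methylpropanoyl)oxy]-2-[(4,4,5,5-tetramethyl-1,3,2-dioxaborolan-2-yl)methyl]-6-[(triethylsilyl)oxy]oct-2-en-7-ynoate | C#C[C@@](C)(C[C@@H](OC(=O)C(C)C)/C=C(\CB1OC(C)(C)C(C)(C)O1)C(=O)OC)O[Si](CC)(CC)CC
F7 | step 12 | (4Z,6S,7R,8R,10R)-1,13-bis(diethylamino)-15-{[tert-butyl(diphenyl)silyl]oxy}-10-hydroxy-8-[(2-methylpropanoyl)oxy]-3-oxogermacra-1,4-dien-12,6-olide (C11 epimers) | CCN(CC)CC1C(=O)O[C@H]2/C=C(/CO[Si](c3ccccc3)(c3ccccc3)C(C)(C)C)C(=O)C=C(N(CC)CC)[C@](C)(O)C[C@@H](OC(=O)C(C)C)[C@@H]12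
F8 | step 12 | (4Z,6S,7R,8R,10R)-13-(diethylamino)-15-{[tert-butyl(diphenyl)silyl]oxy}-8-[(2-methylpropanoyl)oxy]-1-oxo-3,10-epoxygermacra-2,4-dien-12,6-olide (C11 epimers) | CCN(CC)CC1C(=O)O[C@H]2/C=C(/CO[Si](c4ccccc4)(c4ccccc4)C(C)(C)C)C3=CC(=O)[C@@](C)(C[C@@H](OC(=O)C(C)C)[C@@H]12)O3
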